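The arene (C1'–C6', C1' on benzylic C1) is a 5-substituted cyclohexane-1,3-dione in disguise: C3' and C5', the two oxygen-bearing ring carbons, become the dione carbonyls, indistinguishable until one is converted into its methyl enol ether. The route rests on cutting C1'–C2' and C3'–C4'. One Michael–Claisen operation with dimethyl malonate forms both bonds and closes the six-membered carbocycle. Its precursor is the linear (E)-enone 11, a heptadec-3-ene-2,12-dione that already holds the silylated (R)-carbinol (future C2) and the future C8 ketone. Because the phenol appears only in the last step, C2–OH is acetylated with nothing to compete.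

Key step: step 7

Remark: chain locants C1–C13 and ring locants C1'–C6' are those of the target, which is (2R); pentylmagnesium bromide and the salt-free allylborane of step 4 are assumed to be used as purchased solutions.

Step 1
Reactants: 1 cycloheptanone; 2 pentylmagnesium bromide
Product: 3 1-pentylcycloheptan-1-ol
Conditions: Et2O, 0 °C → rt; aq NH4Cl
Reagents that add atoms: none
Why: Grignard 1,2-addition of a primary alkylmagnesium bromide to an unhindered cyclic ketone should give the tertiary alcohol; no stereocentre is formed.

Step 2
Reactants: 3 1-pentylcycloheptan-1-ol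
Product: 4 1-pentylcyclohept-1-ene
Conditions: TsOH·H2O (5 mol %), toluene, reflux (Dean–Stark)
Reagents that add atoms: none
Why: Acid-catalysed E1 dehydration of the tertiary alcohol under equilibrating conditions should favour the endocyclic trisubstituted alkene; any exocyclic isomer is purged in step 3 because its ozonolysis fragments (cycloheptanone, pentanal) are volatile.

Step 3
Reactants: 4 1-pentylcyclohept-1-ene
Product: 6 7-oxododecanal, via secondary ozonide 5 (not isolated)
Conditions: O3, CH2Cl2, −78 °C; then PPh3, −78 °C → rt
Reagents that add atoms: ozone, [O-][O+]=O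
Why: Ozonolysis (Criegee mechanism) with reductive work-up should open the ring to the 1,7-keto aldehyde, which is kept neutral and used at once to avoid intramolecular aldol condensation.

Step 4
Reactants: 6 7-oxododecanal
Product: 8 (4R)-4-hydroxypentadec-1-en-10-one, via borinate ester 7 (not isolated)
Conditions: (−)-Ipc2B(allyl) (1.1 equiv, salt-free), Et2O, −78 °C; then 3 M NaOH, 30% H2O2, 0 °C → rt
Reagents that add atoms: (−)-B-allyldiisopinocampheylborane (the enantiomer made from (+)-α-pinene), C=CCB([C@@H]1C[C@@H]2C[C@H]([C@H]1C)C2(C)C)[C@@H]1C[C@@H]2C[C@H]([C@H]1C)C2(C)C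
Why: Brown asymmetric allylboration delivers allyl through a chair six-membered transition state to the Si face of the unbranched aldehyde, which sets the carbinol as R (later C2 of the target); at −78 °C the aldehyde reacts far faster than the dialkyl ketone.

Step 5
Reactants: 8 (4R)-4-hydroxypentadec-1-en-10-one
Product: 9 (4R)-4-(tert-butyldimethylsilyloxy)pentadec-1-en-10-one
Conditions: TBSCl, imidazole, DMF, rt
Reagents that add atoms: tert-butyldimethylsilyl chloride, CC(C)(C)[Si](C)(C)Cl
Why: Imidazole-promoted silylation of a secondary alcohol gives an ether that tolerates metathesis and methoxide, blocks lactonisation in step 7 and is removed at no extra cost in step 8.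

Step 6
Reactants: 9 (4R)-4-(tert-butyldimethylsilyloxy)pentadec-1-en-10-one; 10 but-3-en-2-one
Product: 11 (3E,6R)-6-(tert-butyldimethylsilyloxy)heptadec-3-ene-2,12-dione
Conditions: 10 (4 equiv), second-generation Hoveyda–Grubbs catalyst RuCl2(H2IMes)(=CH-C6H4-2-OiPr) (3 mol %), CH2Cl2, 40 °C
Reagents that add atoms: none
Why: Olefin cross-metathesis of a terminal alkene with an excess of an electron-poor vinyl ketone should be selective for the cross product and give the (E)-enone under thermodynamic control, without passing through an elimination-prone β-silyloxy aldehyde.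

Step 7
Reactants: 11 (3E,6R)-6-(tert-butyldimethylsilyloxy)heptadec-3-ene-2,12-dione; 12 dimethyl malonate
Product: 16 5-[(2R)-2-(tert-butyldimethylsilyloxy)-8-oxotridecyl]cyclohexane-1,3-dione, via Michael adduct 13 (not isolated), via cyclic keto ester 14 (not isolated), via keto acid 15 (not isolated)
Conditions: 12 (1.5 equiv), NaOMe (0.2 equiv), MeOH, 0 °C → rt; then NaOMe (1.5 equiv), reflux; then 2 M aq NaOH, 70 °C; then 1 M HCl to pH 3, 60 °C
Reagents that add atoms: none
Why: With only catalytic methoxide at 0 °C the malonate anion adds to C4 of the (E)-enone (Michael addition) to give keto diester 13; the full charge of methoxide at reflux then lets the methyl-ketone enolate (C1) attack one ester carbonyl (Claisen condensation) to give 14, whose deprotonation as a cyclic β-dicarbonyl pulls the equilibrium forward, and hydroxide followed by mild acid removes the remaining ester as CO2 by way of acid 15. The closest known reaction type is the classical Michael–Claisen preparation of 5-substituted cyclohexane-1,3-diones from enones and malonate esters. The one ring is closed in the 6-exo-trig mode, the enolate carbon attacking an ester C=O whose oxygen stays outside the ring, so that the future arene bonds C1'–C2' (Michael) and C3'–C4' (Claisen) are made in a single flask. No lasting stereocentre is created, since the side-chain-bearing ring carbon of 16 carries two identical arms, and the (R)-carbinol carbon is not α to any carbonyl and cannot epimerise. The selectivity needed is conjugate addition ahead of γ-deprotonation (C5–H) with expulsion of the δ-silyloxy group; it is secured by letting the weakly basic malonate anion consume the enone before stoichiometric base and heat are applied, because once C3=C4 is saturated the silyloxy group is no longer β to an acidic carbon. The silyl ether also keeps the C6 oxygen from lactonising onto a malonate ester, and the C12 ketone is a spectator because its enolates could reach an ester only through a ring of ten or more atoms.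

Step 8
Reactants: 16 5-[(2R)-2-(tert-butyldimethylsilyloxy)-8-oxotridecyl]cyclohexane-1,3-dione
Product: 18 5-[(2R)-2-hydroxy-8-oxotridecyl]-3-methoxycyclohex-2-en-1-one, via silylated enol ether 17 (not isolated)
Conditions: TsOH·H2O (0.2 equiv), MeOH, rt; then H2O (5 vol %), 15 min; then NaHCO3
Reagents that add atoms: methanol, CO
Why: Acid-catalysed condensation of the cyclic 1,3-dione with methanol gives the vinylogous methyl ester 17 (either carbonyl gives the same product) and the same acid then methanolyses the secondary silyl ether; the new ring stereocentre forms as a mixture that is erased on aromatisation, and the short aqueous acid hold returns any C8 dimethyl ketal to the ketone.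

Step 9
Reactants: 18 5-[(2R)-2-hydroxy-8-oxotridecyl]-3-methoxycyclohex-2-en-1-one
Product: 19 (2R)-1-(5-methoxy-3-oxocyclohex-4-en-1-yl)-8-oxotridecan-2-yl acetate
Conditions: Ac2O, pyridine, DMAP (cat.), CH2Cl2, 0 °C → rt
Reagents that add atoms: acetic anhydride, CC(=O)OC(C)=O
Why: DMAP-catalysed acylation of the only hydroxyl group proceeds with retention at C2, and no phenol exists yet to compete.

Step 10
Reactants: 19 (2R)-1-(5-methoxy-3-oxocyclohex-4-en-1-yl)-8-oxotridecan-2-yl acetate
Product: 21 (2R)-1-(3-hydroxy-5-methoxyphenyl)-8-oxotridecan-2-yl acetate, via ring dienol 20 (not isolated)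
Conditions: DDQ (1.2 equiv), TsOH (10 mol %), 1,4-dioxane, 80 °C
Reagents that add atoms: none
Why: Quinone dehydrogenation: acid-promoted enolisation gives the 1,3-dioxygenated dienol 20, from which DDQ abstracts hydride to a cation that is the ring-protonated arene and loses a proton to the phenol, whereas the saturated acyclic ketone and the acetate have no comparably stabilised pathway, in line with DDQ dehydrogenation of steroidal enones that carry saturated ketones and acetates.

Compound list
1 | cycloheptanone | O=C1CCCCCC1 | starting material
2 | pentylmagnesium bromide | CCCCC[Mg]Br | starting material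
3 | 1-pentylcycloheptan-1-ol | CCCCCC1(O)CCCCCC1 | intermediate
4 | 1-pentylcyclohept-1-ene | CCCCCC1=CCCCCC1 | intermediate
5 | 1-pentyl-8,9,10-trioxabicyclo[5.2.1]decane (secondary ozonide, racemic) | CCCCCC12CCCCCC(O1)OO2 | intermediate (not isolated)
6 | 7-oxododecanal | CCCCCC(=O)CCCCCC=O | intermediate
7 | (4R)-10-oxopentadec-1-en-4-yl diisopinocampheylborinate (Ipc groups as in the reagent) | CCCCCC(=O)CCCCC[C@H](CC=C)OB([C@@H]1C[C@@H]2C[C@H]([C@H]1C)C2(C)C)[C@@H]1C[C@@H]2C[C@H]([C@H]1C)C2(C)C | intermediate (not isolated)
8 | (4R)-4-hydroxypentadec-1-en-10-one | CCCCCC(=O)CCCCC[C@H](CC=C)O | intermediate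
9 | (4R)-4-(tert-butyldimethylsilyloxy)pentadec-1-en-10-one | CCCCCC(=O)CCCCC[C@H](CC=C)O[Si](C)(C)C(C)(C)C | intermediate
10 | but-3-en-2-one (methyl vinyl ketone) | CC(=O)C=C | starting material
11 | (3E,6R)-6-(tert-butyldimethylsilyloxy)heptadec-3-ene-2,12-dione | CCCCCC(=O)CCCCC[C@H](C/C=C/C(C)=O)O[Si](C)(C)C(C)(C)C | intermediate (key-step precursor)
12 | dimethyl malonate | COC(=O)CC(=O)OC | starting material
13 | dimethyl 2-[(6R)-6-(tert-butyldimethylsilyloxy)-2,12-dioxoheptadecan-4-yl]propanedioate (epimers at C4) | CCCCCC(=O)CCCCC[C@H](CC(CC(C)=O)C(C(=O)OC)C(=O)OC)O[Si](C)(C)C(C)(C)C | intermediate (not isolated)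
14 | methyl 2-[(2R)-2-(tert-butyldimethylsilyloxy)-8-oxotridecyl]-4,6-dioxocyclohexane-1-carboxylate (ring diastereomers; sodium enolate in the flask) | CCCCCC(=O)CCCCC[C@H](CC1CC(=O)CC(=O)C1C(=O)OC)O[Si](C)(C)C(C)(C)C | intermediate (not isolated)
15 | 2-[(2R)-2-(tert-butyldimethylsilyloxy)-8-oxotridecyl]-4,6-dioxocyclohexane-1-carboxylic acid | CCCCCC(=O)CCCCC[C@H](CC1CC(=O)CC(=O)C1C(=O)O)O[Si](C)(C)C(C)(C)C | intermediate (not isolated)
16 | 5-[(2R)-2-(tert-butyldimethylsilyloxy)-8-oxotridecyl]cyclohexane-1,3-dione | CCCCCC(=O)CCCCC[C@H](CC1CC(=O)CC(=O)C1)O[Si](C)(C)C(C)(C)C | intermediate (key-step product)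
17 | 5-[(2R)-2-(tert-butyldimethylsilyloxy)-8-oxotridecyl]-3-methoxycyclohex-2-en-1-one (epimers at ring C5) | CCCCCC(=O)CCCCC[C@H](CC1CC(=O)C=C(OC)C1)O[Si](C)(C)C(C)(C)C | intermediate (not isolated)
18 | 5-[(2R)-2-hydroxy-8-oxotridecyl]-3-methoxycyclohex-2-en-1-one (epimers at ring C5) | CCCCCC(=O)CCCCC[C@H](CC1CC(=O)C=C(OC)C1)O | intermediate
19 | (2R)-1-(5-methoxy-3-oxocyclohex-4-en-1-yl)-8-oxotridecan-2-yl acetate (epimers at ring C1) | CCCCCC(=O)CCCCC[C@H](CC1CC(=O)C=C(OC)C1)OC(C)=O | intermediate
20 | (2R)-1-(3-hydroxy-5-methoxycyclohexa-2,4-dien-1-yl)-8-oxotridecan-2-yl acetate | CCCCCC(=O)CCCCC[C@H](CC1C=C(O)C=C(OC)C1)OC(C)=O | intermediate (not isolated)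
21 | (2R)-1-(3-hydroxy-5-methoxyphenyl)-8-oxotridecan-2-yl acetate | CCCCCC(=O)CCCCC[C@H](Cc1cc(O)cc(OC)c1)OC(C)=O | target

Total step count: 10. Longest linear sequence: 10 steps (from cycloheptanone 1).

Steps most likely to fail

1. Step 7. Methoxide may remove a γ-proton of enone 11 before the malonate has added, and the dienolate then expels the δ-silyloxy group. A second failure is early loss of silicon, after which the C6 oxygen lactonises onto a malonate ester. The fallback sets out from 9 and rejoins the route at 14, hence at 16. It exchanges donor and acceptor so that the acceptor is an enoate, whose γ-protons are far less acidic. Cross-metathesis of 9 with methyl acrylate (second-generation Hoveyda–Grubbs catalyst, CH2Cl2, 40 °C) should give methyl (2E,5R)-5-(tert-butyldimethylsilyloxy)-11-oxohexadec-2-enoate F1. Michael–Claisen annulation of F1 with methyl acetoacetate (NaOMe, MeOH, reflux) should pass through dimethyl 2-acetyl-3-[(2R)-2-(tert-butyldimethylsilyloxy)-8-oxotridecyl]pentanedioate F2. Attack of the acetyl methyl enolate on the former acrylate ester then closes the same cyclic keto ester 14, which is saponified and decarboxylated as in step 7 to give 16.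

2. Step 10. Enolisation of the vinylogous ester toward the ring may be slow, so that aromatisation stalls. Hydride abstraction may also compete at the enol of the C8 ketone, or the acid may hydrolyse the enol ether. The fallback sets out from 19 and returns at 21. It replaces quinone hydride abstraction by catalytic aerobic dehydrogenation with divalent palladium: Pd(O2CCF3)2 (5 mol %), 2-(dimethylamino)pyridine (10 mol %), TsOH (20 mol %), O2 (1 atm), DMSO, 80 °C. α'-Palladation of the ring ketone and β-hydride elimination should give the cross-conjugated dienone (2R)-1-(5-methoxy-3-oxocyclohexa-1,4-dien-1-yl)-8-oxotridecan-2-yl acetate F3, which tautomerises to 21. The zerovalent palladium formed is reoxidised by O2.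

3. Step 6. The catalyst may be deactivated, the vinyl ketone may oligomerise, or 9 may homodimerise, leaving conversion incomplete. The fallback sets out from 9 and returns at 11 by stepwise olefination. Ozonolysis of 9 (O3, CH2Cl2, −78 °C; then PPh3) should proceed through the ozonide 3-[(2R)-2-(tert-butyldimethylsilyloxy)-8-oxotridecyl]-1,2,4-trioxolane F4 to (3R)-3-(tert-butyldimethylsilyloxy)-9-oxotetradecanal F5. This β-silyloxy aldehyde is used crude in a Wittig reaction with the stabilised ylide 1-(triphenylphosphoranylidene)propan-2-one (CH2Cl2, rt → 40 °C), which should give the (E)-enone 11.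

Further compounds
F1 | step 7 | methyl (2E,5R)-5-(tert-butyldimethylsilyloxy)-11-oxohexadec-2-enoate | CCCCCC(=O)CCCCC[C@H](C/C=C/C(=O)OC)O[Si](C)(C)C(C)(C)C
F2 | step 7 | dimethyl 2-acetyl-3-[(2R)-2-(tert-butyldimethylsilyloxy)-8-oxotridecyl]pentanedioate | CCCCCC(=O)CCCCC[C@H](CC(CC(=O)OC)C(C(C)=O)C(=O)OC)O[Si](C)(C)C(C)(C)C
F3 | step 10 | (2R)-1-(5-methoxy-3-oxocyclohexa-1,4-dien-1-yl)-8-oxotridecan-2-yl acetate | CCCCCC(=O)CCCCC[C@H](CC1=CC(=O)C=C(OC)C1)OC(C)=O
F4 | step 6 | 3-[(2R)-2-(tert-butyldimethylsilyloxy)-8-oxotridecyl]-1,2,4-trioxolane | CCCCCC(=O)CCCCC[C@H](CC1OCOO1)O[Si](C)(C)C(C)(C)C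
F5 | step 6 | (3R)-3-(tert-butyldimethylsilyloxy)-9-oxotetradecanal | CCCCCC(=O)CCCCC[C@H](CC=O)O[Si](C)(C)C(C)(C)C
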